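**Plan**
- Numbering: ring C1' (carbinol), C2' (methyl-bearing) =C3', C4' (ketone), C5', C6' (quaternary, carrying the C9' methyl and C8'H2–O); side chain C1–C5 with C5 on C1'.
- Cuts, in retrosynthetic order: both carboxyls (allyl esters); C3–C4 (vinyl iodide plus Z-stannyl crotonate); C4=C5 (iodo-olefination of a C1' aldehyde kept as its dimethyl acetal); the O8'–acyl bond (hydroxymethylglutarate half-ester); ring bond C1'–C6' (aldol) together with the C1'/C4' carbonyl pair (furan); furan–C5' (conjugate addition to methacrolein).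
- Enabling feature: C1'(O)–C2'(CH3)=C3'H–C4'(=O) with its cis ring alkene is an opened 2,5-disubstituted 3-methylfuran, and C6' is the α-carbon of an aldehyde (C8'), so the only ring closes through the aldol bond C1'–C6'.
- Forward order: furfural acetal, C5'–C6'–C8' chain, one-flask furan opening and aldol (the single ring), reduction, O8' esterification, C4' reoxidation, C5 aldehyde, E-vinyl iodide, dienoate, deallylation; half-ester and stannane are made separately.
- Stereochemistry: C1' and C6' from the chiral amine in the aldol (OH trans to C8'). The glutarate carbinol comes from (R)-mevalonolactone, whose C1 carboxyl becomes the O8' ester and whose C5 is oxidised to the free acid. 4E comes from the Takai olefination and 2Z from the Z-stannane.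

Key step: step 3

Assumption: the sense of induction in step 3 is assigned from the hydrogen-bonded enamine model of proline-type enolexo aldolisations, which points to the (R)-configured pyrrolidine catalyst for (1R,2R)-10; the antipodal catalyst is equally available should the model fail.

**Step 1**
Reactants: 1 3-methylfuran-2-carbaldehyde
Product: 2 2-(dimethoxymethyl)-3-methylfuran
Conditions: HC(OMe)3, MeOH, p-TsOH·H2O (cat.), rt; Et3N quench
Reagents that add atoms: trimethyl orthoformate, COC(OC)OC
Why: Acid-catalysed acetalisation with the orthoformate as water scavenger masks the aldehyde for the lithiation and supplies the group that later activates the C1' ketone and becomes C5.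

**Step 2**
Reactants: 2 2-(dimethoxymethyl)-3-methylfuran; 3 methacrolein
Product: 7 3-[5-(dimethoxymethyl)-4-methylfuran-2-yl]-2-methylpropanal (racemic), via furyllithium 4 (not isolated), via furylmagnesium bromide 5 (not isolated), via silyl enol ether 6 (not isolated)
Conditions: n-BuLi, THF, −78 to 0 °C; MgBr2·OEt2, −78 °C; CuBr·SMe2 (10 mol %), TMSCl, DMPU, then 3, −78 to −40 °C; then K2CO3, MeOH, 0 °C
Reagents that add atoms: none
Why: The only free furan α-position is lithiated and the derived Grignard reagent adds 1,4 to the enal in a copper-catalysed, TMSCl-accelerated conjugate addition, the silyl enol ether being cleaved by basic methanolysis that spares the acetal; the new α-centre is racemic and is erased in step 3.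

**Step 3**
Reactants: 7 3-[5-(dimethoxymethyl)-4-methylfuran-2-yl]-2-methylpropanal
Product: 10 (1R,2R)-2-(dimethoxymethyl)-2-hydroxy-1,3-dimethyl-5-oxocyclohex-3-ene-1-carbaldehyde, via endoperoxide 8 (not isolated), via Z-enedione 9 (not isolated)
Conditions: O2, tetraphenylporphyrin (cat.), visible light, CH2Cl2, −78 °C; Me2S, −78 to 0 °C; (R)-5-(pyrrolidin-2-yl)-1H-tetrazole (20 mol %), 0 °C to rt, dark
Reagents that add atoms: dioxygen, O=O
Why: Proposed new method: sensitised singlet oxygen adds [4+2] across the furan α-carbons to give endoperoxide 8, Me2S reduces the O–O bond to the cis-enedione 9 (closest known: singlet-oxygen opening of 2,5-disubstituted furans to Z-ene-1,4-diones), and the pyrrolidine catalyst then condenses with the aldehyde so that both C6' epimers converge on one enamine whose carbon C6' attacks the C1' ketone, made more electrophilic by its dimethoxymethyl neighbour (closest known: proline-type enolexo aldolisation of keto aldehydes and amine-catalysed aldols of α-branched aldehydes). The six-membered ring closes in the 6-(enolexo)-exo-trig mode, which is possible only because the cis C2'=C3' bond inherited from the furan holds C1' over the enamine. C6' and C1' are set together in a hydrogen-bonded transition state in which the tetrazole N–H of the E-enamine bridges to the ketone oxygen: O1' and the enamine carbon C8' lie gauche and pseudo-equatorial, while the dimethoxymethyl group and the C6' methyl lie anti and pseudo-axial, free of A(1,2) strain with the C2' methyl, which should give the anti aldol with OH trans to CHO. The absolute sense follows from the enamine face that carries the tetrazole, which for the (R)-catalyst is the face needed for (1R,2R)-10. The step needs the aldehyde enamine to outrun five-ring aldolisation from C5', amine conjugate addition and Z-to-E isomerisation of the enedione: a secondary amine cannot drain the 1,4-keto aldehyde as a pyrrole (Paal–Knorr), its acidic partner keeps conjugate addition reversible, and the acetal on C1' offers no further acceptor site. Aldol 10 is not stored but reduced at once in step 4.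

**Step 4**
Reactants: 10 (1R,2R)-2-(dimethoxymethyl)-2-hydroxy-1,3-dimethyl-5-oxocyclohex-3-ene-1-carbaldehyde
Product: 11 (1R,6S)-1-(dimethoxymethyl)-6-(hydroxymethyl)-2,6-dimethylcyclohex-2-ene-1,4-diol (both C4 epimers)
Conditions: NaBH4, CeCl3·7H2O, MeOH, −78 to 0 °C
Reagents that add atoms: none
Why: Luche reduction delivers hydride 1,2 to the enone and also reduces the aldehyde, which closes the retro-aldol pathway and leaves no enone to which the new O8' hydroxyl could add (phaseic-type cyclisation); the C4' carbinol forms uncontrolled and is reoxidised in step 10.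

**Step 5**
Reactants: 12 (R)-mevalonolactone
Product: 14 4-methoxybenzyl (3R)-3,5-dihydroxy-3-methylpentanoate, via potassium (R)-mevalonate 13 (not isolated)
Conditions: KOH (1 equiv), H2O, rt; concentrate; 4-methoxybenzyl chloride, DMF, rt
Reagents that add atoms: potassium hydroxide, [K+].[OH-]; 4-methoxybenzyl chloride, COc1ccc(CCl)cc1
Why: Saponification opens the lactone and SN2 O-alkylation of the carboxylate fixes C1 as a PMB ester, which distinguishes the two ends of the chain without touching the carbinol centre; 14 is used at once to avoid relactonisation.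

**Step 6**
Reactants: 14 4-methoxybenzyl (3R)-3,5-dihydroxy-3-methylpentanoate
Product: 15 (3R)-3-hydroxy-5-[(4-methoxybenzyl)oxy]-3-methyl-5-oxopentanoic acid
Conditions: TEMPO (cat.), PhI(OAc)2, MeCN/H2O, rt
Reagents that add atoms: water, O
Why: Oxoammonium (TEMPO/PhI(OAc)2) oxidation takes the primary alcohol through the aldehyde hydrate to the acid and cannot oxidise the tertiary alcohol.

**Step 7**
Reactants: 15 (3R)-3-hydroxy-5-[(4-methoxybenzyl)oxy]-3-methyl-5-oxopentanoic acid
Product: 16 1-(4-methoxybenzyl) 5-(prop-2-enyl) (3R)-3-hydroxy-3-methylpentanedioate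
Conditions: allyl bromide, KHCO3, DMF, rt
Reagents that add atoms: allyl bromide, C=CCBr
Why: Carboxylate O-alkylation under bicarbonate conditions is mild enough to leave the β-hydroxy diester intact.

**Step 8**
Reactants: 16 1-(4-methoxybenzyl) 5-(prop-2-enyl) (3R)-3-hydroxy-3-methylpentanedioate
Product: 17 (3S)-3-hydroxy-3-methyl-5-oxo-5-(prop-2-enyloxy)pentanoic acid
Conditions: TFA, anisole, CH2Cl2, 0 °C
Reagents that add atoms: none
Why: Acidolysis of the PMB ester (anisole traps the benzylic cation) frees the former C1 carboxyl while the allyl ester survives; the centre is untouched and reads S only because the ranks of its two arms are exchanged.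

**Step 9**
Reactants: 11 (1R,6S)-1-(dimethoxymethyl)-6-(hydroxymethyl)-2,6-dimethylcyclohex-2-ene-1,4-diol; 17 (3S)-3-hydroxy-3-methyl-5-oxo-5-(prop-2-enyloxy)pentanoic acid
Product: 18 [(1S,2R)-2-(dimethoxymethyl)-2,5-dihydroxy-1,3-dimethylcyclohex-3-en-1-yl]methyl prop-2-enyl (3R)-3-hydroxy-3-methylpentanedioate (both C5 epimers)
Conditions: DCC, DMAP (cat.), CH2Cl2, 0 °C, 17 as limiting reagent
Reagents that add atoms: none
Why: In this Steglich esterification the primary O8' hydroxyl should react ahead of the secondary allylic O4' and the two tertiary hydroxyls, and it is acylated while C4' is still a carbinol so that no free O8' hydroxyl ever faces the enone.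

**Step 10**
Reactants: 18 [(1S,2R)-2-(dimethoxymethyl)-2,5-dihydroxy-1,3-dimethylcyclohex-3-en-1-yl]methyl prop-2-enyl (3R)-3-hydroxy-3-methylpentanedioate
Product: 19 [(1S,2R)-2-(dimethoxymethyl)-2-hydroxy-1,3-dimethyl-5-oxocyclohex-3-en-1-yl]methyl prop-2-enyl (3R)-3-hydroxy-3-methylpentanedioate
Conditions: MnO2 (excess), CH2Cl2, rt
Reagents that add atoms: none
Why: MnO2 oxidises only the allylic secondary alcohol, which restores the enone and merges the C4' epimers; tertiary alcohols, acetal and esters are inert.

**Step 11**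
Reactants: 19 [(1S,2R)-2-(dimethoxymethyl)-2-hydroxy-1,3-dimethyl-5-oxocyclohex-3-en-1-yl]methyl prop-2-enyl (3R)-3-hydroxy-3-methylpentanedioate
Product: 20 [(1S,2R)-2-formyl-2-hydroxy-1,3-dimethyl-5-oxocyclohex-3-en-1-yl]methyl prop-2-enyl (3R)-3-hydroxy-3-methylpentanedioate
Conditions: 2 M aq. HCl, THF, 0 °C to rt; used crude
Reagents that add atoms: water, O
Why: Aqueous acid hydrolysis of the dimethyl acetal is slowed but not prevented by the α-hydroxyl, the enone disfavours ionisation of the tertiary allylic alcohol, and the aldehyde is taken on at once to avoid α-ketol rearrangement.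

**Step 12**
Reactants: 20 [(1S,2R)-2-formyl-2-hydroxy-1,3-dimethyl-5-oxocyclohex-3-en-1-yl]methyl prop-2-enyl (3R)-3-hydroxy-3-methylpentanedioate
Product: 21 [(1S,2R)-2-hydroxy-2-[(E)-2-iodoethenyl]-1,3-dimethyl-5-oxocyclohex-3-en-1-yl]methyl prop-2-enyl (3R)-3-hydroxy-3-methylpentanedioate
Conditions: CrCl2, CHI3, THF/dioxane, 0 °C to rt, dark
Reagents that add atoms: iodoform, IC(I)I
Why: Takai olefination adds the geminal dichromium reagent to the aldehyde only (ketone and esters are spared) and the anti elimination of the adduct should give the E-vinyl iodide, which fixes the 4E geometry.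

**Step 13**
Reactants: 22 but-2-ynoic acid
Product: 23 prop-2-enyl but-2-ynoate
Conditions: allyl bromide, KHCO3, DMF, rt
Reagents that add atoms: allyl bromide, C=CCBr
Why: Carboxylate O-alkylation gives the allyl ynoate without base strong enough to isomerise the alkyne.

**Step 14**
Reactants: 23 prop-2-enyl but-2-ynoate
Product: 25 prop-2-enyl (Z)-3-(trimethylstannyl)but-2-enoate, via alkenylcuprate adduct 24 (not isolated)
Conditions: (Me3Sn)2, MeLi, THF, −20 °C; PhSCu, −20 °C; 23, −78 to −48 °C, 4 h; MeOH, −78 °C
Reagents that add atoms: hexamethylditin, C[Sn](C)(C)[Sn](C)(C)C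
Why: Stannylcupration of the ynoate under thermodynamic control lets the first-formed syn adduct equilibrate through the allenoate to the isomer with tin cis to the ester before protonation, which gives the Z-stannane.

**Step 15**
Reactants: 21 [(1S,2R)-2-hydroxy-2-[(E)-2-iodoethenyl]-1,3-dimethyl-5-oxocyclohex-3-en-1-yl]methyl prop-2-enyl (3R)-3-hydroxy-3-methylpentanedioate; 25 prop-2-enyl (Z)-3-(trimethylstannyl)but-2-enoate
Product: 26 prop-2-enyl (2Z,4E)-5-[(1R,6S)-1-hydroxy-6-({[(3R)-3-hydroxy-3-methyl-5-oxo-5-(prop-2-enyloxy)pentanoyl]oxy}methyl)-2,6-dimethyl-4-oxocyclohex-2-en-1-yl]-3-methylpenta-2,4-dienoate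
Conditions: copper thiophene-2-carboxylate Cu(O2CC4H3S) (1.5 equiv), NMP, 0 °C to rt, dark
Reagents that add atoms: none
Why: In this copper-mediated Stille-type coupling tin-to-copper transmetalation, assisted by the cis ester, and reaction with the vinyl iodide join C3 to C4 with retention at both alkenes, and the absence of zerovalent palladium leaves the two allyl esters untouched.

**Step 16**
Reactants: 26 prop-2-enyl (2Z,4E)-5-[(1R,6S)-1-hydroxy-6-({[(3R)-3-hydroxy-3-methyl-5-oxo-5-(prop-2-enyloxy)pentanoyl]oxy}methyl)-2,6-dimethyl-4-oxocyclohex-2-en-1-yl]-3-methylpenta-2,4-dienoate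
Product: 27 (2Z,4E)-5-[(1R,6S)-6-({[(3R)-4-carboxy-3-hydroxy-3-methylbutanoyl]oxy}methyl)-1-hydroxy-2,6-dimethyl-4-oxocyclohex-2-en-1-yl]-3-methylpenta-2,4-dienoic acid
Conditions: Pd(PPh3)4 (5 mol %), morpholine, THF, rt, dark; aq. NaH2PO4 (pH 3) work-up
Reagents that add atoms: none
Why: Tsuji–Trost deallylation ionises both allyl esters with zerovalent palladium and morpholine captures the allyl groups under neutral conditions that should spare the O8' ester, the tertiary alcohols and the light- and acid-sensitive Z,E-dienoic acid.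

**Compound list**
1 | 3-methylfuran-2-carbaldehyde | Cc1ccoc1C=O | starting material
2 | 2-(dimethoxymethyl)-3-methylfuran | COC(OC)c1occc1C | intermediate
3 | methacrolein (2-methylprop-2-enal) | CC(=C)C=O | starting material
4 | [5-(dimethoxymethyl)-4-methylfuran-2-yl]lithium (not isolated) | [Li]c1cc(C)c(C(OC)OC)o1 | intermediate
5 | [5-(dimethoxymethyl)-4-methylfuran-2-yl]magnesium bromide (not isolated) | Br[Mg]c1cc(C)c(C(OC)OC)o1 | intermediate
6 | {3-[5-(dimethoxymethyl)-4-methylfuran-2-yl]-2-methylprop-1-enoxy}trimethylsilane, E/Z mixture (not isolated) | COC(OC)c1oc(CC(C)=CO[Si](C)(C)C)cc1C | intermediate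
7 | 3-[5-(dimethoxymethyl)-4-methylfuran-2-yl]-2-methylpropanal (racemic) | COC(OC)c1oc(CC(C)C=O)cc1C | intermediate
8 | 3-[1-(dimethoxymethyl)-6-methyl-2,3,7-trioxabicyclo[2.2.1]hept-5-en-4-yl]-2-methylpropanal (not isolated) | COC(OC)C12OOC(CC(C)C=O)(O1)C=C2C | intermediate
9 | (5Z)-8,8-dimethoxy-2,6-dimethyl-4,7-dioxooct-5-enal (not isolated) | COC(OC)C(=O)/C(C)=C\C(=O)CC(C)C=O | intermediate
10 | (1R,2R)-2-(dimethoxymethyl)-2-hydroxy-1,3-dimethyl-5-oxocyclohex-3-ene-1-carbaldehyde | CC1=CC(=O)C[C@@](C)(C=O)[C@@]1(O)C(OC)OC | intermediate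
11 | (1R,6S)-1-(dimethoxymethyl)-6-(hydroxymethyl)-2,6-dimethylcyclohex-2-ene-1,4-diol (both C4 epimers) | CC1=CC(O)C[C@@](C)(CO)[C@@]1(O)C(OC)OC | intermediate
12 | (R)-mevalonolactone, (4R)-4-hydroxy-4-methyloxan-2-one | C[C@@]1(O)CCOC(=O)C1 | starting material
13 | potassium (3R)-3,5-dihydroxy-3-methylpentanoate (not isolated) | C[C@@](CC(=O)[O-])(O)CCO.[K+] | intermediate
14 | 4-methoxybenzyl (3R)-3,5-dihydroxy-3-methylpentanoate | C[C@@](CC(=O)OCc1ccc(OC)cc1)(O)CCO | intermediate
15 | (3R)-3-hydroxy-5-[(4-methoxybenzyl)oxy]-3-methyl-5-oxopentanoic acid | C[C@@](CC(=O)OCc1ccc(OC)cc1)(O)CC(=O)O | intermediate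
16 | 1-(4-methoxybenzyl) 5-(prop-2-enyl) (3R)-3-hydroxy-3-methylpentanedioate | C[C@@](CC(=O)OCc1ccc(OC)cc1)(O)CC(=O)OCC=C | intermediate
17 | (3S)-3-hydroxy-3-methyl-5-oxo-5-(prop-2-enyloxy)pentanoic acid | C[C@@](CC(=O)O)(O)CC(=O)OCC=C | intermediate
18 | [(1S,2R)-2-(dimethoxymethyl)-2,5-dihydroxy-1,3-dimethylcyclohex-3-en-1-yl]methyl prop-2-enyl (3R)-3-hydroxy-3-methylpentanedioate (both C5 epimers) | CC1=CC(O)C[C@@](C)(COC(=O)C[C@](C)(O)CC(=O)OCC=C)[C@@]1(O)C(OC)OC | intermediate
19 | [(1S,2R)-2-(dimethoxymethyl)-2-hydroxy-1,3-dimethyl-5-oxocyclohex-3-en-1-yl]methyl prop-2-enyl (3R)-3-hydroxy-3-methylpentanedioate | CC1=CC(=O)C[C@@](C)(COC(=O)C[C@](C)(O)CC(=O)OCC=C)[C@@]1(O)C(OC)OC | intermediate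
20 | [(1S,2R)-2-formyl-2-hydroxy-1,3-dimethyl-5-oxocyclohex-3-en-1-yl]methyl prop-2-enyl (3R)-3-hydroxy-3-methylpentanedioate | CC1=CC(=O)C[C@@](C)(COC(=O)C[C@](C)(O)CC(=O)OCC=C)[C@@]1(O)C=O | intermediate
21 | [(1S,2R)-2-hydroxy-2-[(E)-2-iodoethenyl]-1,3-dimethyl-5-oxocyclohex-3-en-1-yl]methyl prop-2-enyl (3R)-3-hydroxy-3-methylpentanedioate | CC1=CC(=O)C[C@@](C)(COC(=O)C[C@](C)(O)CC(=O)OCC=C)[C@@]1(O)/C=C/I | intermediate
22 | but-2-ynoic acid | CC#CC(=O)O | starting material
23 | prop-2-enyl but-2-ynoate | CC#CC(=O)OCC=C | intermediate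
24 | lithium [(E)-1-(prop-2-enyloxycarbonyl)-2-(trimethylstannyl)prop-1-enyl](phenylthio)cuprate (not isolated) | [Li+].C[Sn](C)(C)/C(C)=C(\C(=O)OCC=C)[Cu-]Sc1ccccc1 | intermediate
25 | prop-2-enyl (Z)-3-(trimethylstannyl)but-2-enoate | C[Sn](C)(C)/C(C)=C\C(=O)OCC=C | intermediate
26 | prop-2-enyl (2Z,4E)-5-[(1R,6S)-1-hydroxy-6-({[(3R)-3-hydroxy-3-methyl-5-oxo-5-(prop-2-enyloxy)pentanoyl]oxy}methyl)-2,6-dimethyl-4-oxocyclohex-2-en-1-yl]-3-methylpenta-2,4-dienoate | CC1=CC(=O)C[C@@](C)(COC(=O)C[C@](C)(O)CC(=O)OCC=C)[C@@]1(O)/C=C/C(C)=C\C(=O)OCC=C | intermediate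
27 | (2Z,4E)-5-[(1R,6S)-6-({[(3R)-4-carboxy-3-hydroxy-3-methylbutanoyl]oxy}methyl)-1-hydroxy-2,6-dimethyl-4-oxocyclohex-2-en-1-yl]-3-methylpenta-2,4-dienoic acid | CC1=CC(=O)C[C@@](C)(COC(=O)C[C@](C)(O)CC(=O)O)[C@@]1(O)/C=C/C(C)=C\C(=O)O | target

**Step count and risks**
Total step count: 16. Longest linear sequence: 10 steps (steps 1–4, 9–12, 15, 16).

Steps most likely to fail:

1. Step 3 (Proposed new method). The amine may be held back by conjugate addition to the cis-enedione, may isomerise the alkene to the trans form that cannot cyclise faster than the enamine closes the ring, may allow five-ring aldolisation from C5', or may give weak facial or anti/syn control. The fallback closes the ring on a saturated substrate with known reactions. It sets out from 7: the same photooxygenation and Me2S reduction give 9, which is not exposed to amine but reduced in the flask with zinc dust in buffered acetic acid to 8,8-dimethoxy-2,6-dimethyl-4,7-dioxooctanal F1. (R)-Proline in DMSO then effects the established 6-enolexo aldolisation of a keto aldehyde that has neither a Michael acceptor nor an alkene geometry to lose, giving (1R,2R)-2-(dimethoxymethyl)-2-hydroxy-1,3-dimethyl-5-oxocyclohexane-1-carbaldehyde F2, a mixture at the methyl-bearing C2' that is of no consequence. IBX in DMSO dehydrogenates the ketone; because C6' is quaternary the new double bond can only be C2'=C3', and the route is rejoined at 10. Any residual antipode would be removed as the diastereomeric ester after step 9.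

2. Step 9. Acylation may spread over O8' and the allylic O4', because the primary hydroxyl is neopentylic. The fallback differentiates the hydroxyls by protection and sets out from 11. Phenylboronic acid ties O1' and O8' into the six-membered cyclic boronate, 8a-(dimethoxymethyl)-4a,8-dimethyl-2-phenyl-4a,5,6,8a-tetrahydro-4H-benzo[d][1,3,2]dioxaborinin-6-ol F3. TBSCl and imidazole silylate the only remaining hydroxyl to give the O4'-TBS ether of that boronate F4. Exchange with pinacol releases (1R,6S)-4-[(tert-butyldimethylsilyl)oxy]-1-(dimethoxymethyl)-6-(hydroxymethyl)-2,6-dimethylcyclohex-2-en-1-ol F5. DCC/DMAP with 17 then meets a single acylable hydroxyl and gives the O4'-TBS ether of 18 F6. TBAF buffered with acetic acid removes the silyl ether and the route is rejoined at 18.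

3. Step 12. The geminal dichromium reagent may add sluggishly to the hindered tertiary α-hydroxy aldehyde, trivalent chromium may trigger α-ketol rearrangement, or divalent chromium may reduce the γ-hydroxy enone. The fallback uses two Wittig olefinations under neutral conditions and sets out from 20. 1-(Triphenylphosphoranylidene)propan-2-one in toluene gives [(1S,2R)-2-hydroxy-1,3-dimethyl-5-oxo-2-[(E)-3-oxobut-1-enyl]cyclohex-3-en-1-yl]methyl prop-2-enyl (3R)-3-hydroxy-3-methylpentanedioate F7. Prop-2-enyl (triphenylphosphoranylidene)acetate in hot toluene then olefinates the side-chain methyl ketone (the hindered ring ketone does not react) to give 26 together with the (2E,4E) isomer of 26 F8. The two are separated by chromatography, F8 is recycled by photoequilibration of the 2,3-double bond, and the route is rejoined at 26 without steps 12 to 15.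

**Further compounds**
F1 | step 3 | 8,8-dimethoxy-2,6-dimethyl-4,7-dioxooctanal | COC(OC)C(=O)C(C)CC(=O)CC(C)C=O
F2 | step 3 | (1R,2R)-2-(dimethoxymethyl)-2-hydroxy-1,3-dimethyl-5-oxocyclohexane-1-carbaldehyde (C3 epimers) | CC1CC(=O)C[C@@](C)(C=O)[C@@]1(O)C(OC)OC
F3 | step 9 | 8a-(dimethoxymethyl)-4a,8-dimethyl-2-phenyl-4a,5,6,8a-tetrahydro-4H-benzo[d][1,3,2]dioxaborinin-6-ol (cyclic O1',O8'-phenylboronate of 11) | CC1=CC(O)C[C@@](C)(COB(c2ccccc2)O3)[C@@]13C(OC)OC
F4 | step 9 | O4'-tert-butyldimethylsilyl ether of the cyclic O1',O8'-phenylboronate of 11 | CC1=CC(O[Si](C)(C)C(C)(C)C)C[C@@](C)(COB(c2ccccc2)O3)[C@@]13C(OC)OC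
F5 | step 9 | (1R,6S)-4-[(tert-butyldimethylsilyl)oxy]-1-(dimethoxymethyl)-6-(hydroxymethyl)-2,6-dimethylcyclohex-2-en-1-ol | CC1=CC(O[Si](C)(C)C(C)(C)C)C[C@@](C)(CO)[C@@]1(O)C(OC)OC
F6 | step 9 | [(1S,2R)-5-[(tert-butyldimethylsilyl)oxy]-2-(dimethoxymethyl)-2-hydroxy-1,3-dimethylcyclohex-3-en-1-yl]methyl prop-2-enyl (3R)-3-hydroxy-3-methylpentanedioate | CC1=CC(O[Si](C)(C)C(C)(C)C)C[C@@](C)(COC(=O)C[C@](C)(O)CC(=O)OCC=C)[C@@]1(O)C(OC)OC
F7 | step 12 | [(1S,2R)-2-hydroxy-1,3-dimethyl-5-oxo-2-[(E)-3-oxobut-1-enyl]cyclohex-3-en-1-yl]methyl prop-2-enyl (3R)-3-hydroxy-3-methylpentanedioate | CC1=CC(=O)C[C@@](C)(COC(=O)C[C@](C)(O)CC(=O)OCC=C)[C@@]1(O)/C=C/C(C)=O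
F8 | step 12 | (2E,4E) isomer of 26 | CC1=CC(=O)C[C@@](C)(COC(=O)C[C@](C)(O)CC(=O)OCC=C)[C@@]1(O)/C=C/C(C)=C/C(=O)OCC=C
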